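all flasks: free catalyst 0.50 mM
- Wednesday's: starting material 0.25 M; one stirred flow tank at steady state, fed with the mixture as stated, mean residence time 25.0 d
- Saturday's: starting material 0.25 M; one stirred flow tank at steady state, fed with the mixture as stated, mean residence time 2.5 d
- Thursday's: starting material 0.25 M (fed, over 2.00 d); a stirred flask in which starting material is dosed at a steady rate over 2.00 d without added volume, worked up at 2.5 d; time 2.5 d
- Tuesday's: starting material 0.25 M; a closed flask charged with all of it at once and left for 2.5 d; time 2.5 d

    starting material + free catalyst → catalyst intermediate A (k1 = 1.43 L mol⁻¹ min⁻¹)
    catalyst intermediate A → catalyst intermediate B (k2 = 0.118 min⁻¹)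
    catalyst intermediate B → free catalyst + product (k3 = 0.387 min⁻¹)

1. the set-up with the highest amount of product at the outlet or at the end, in percent of the starting material put in ("none" if the first two lie within 2 percentage points) (Wednesday's / Saturday's / Thursday's / Tuesday's / none)
2. amount of product at the outlet or at the end, in percent of the starting material put in, Wednesday's
3. amount of product at the outlet or at the end, in percent of the starting material put in, Saturday's
4. amount of product at the outlet or at the end, in percent of the starting material put in, Thursday's
5. amount of product at the outlet or at the end, in percent of the starting material put in, Tuesday's

- the stated concentrations are those of everything mixed, before any reaction; amounts are the same in each set-up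
- the feed brings no volume worth counting
- run time (Thursday's): 2.5 d

If catalyst intermediates A and B are taken at steady state, then free catalyst and both intermediates share the catalyst charge, and a catalyst molecule needs 11.1 min for steps 2 and 3 together. At that turnover, the catalyst charge would pass the whole starting material through in the full-speed time T = 3.84 d, and the steady state is fair because one round is far shorter than that. The catalyst holds hardly any of the charge, so with s the fraction of starting material left, the product fraction p is the rest. Adding the wait for step 1 to that round gives the saturation law dp/dt = s/[T(κ + s)], with half-saturation fraction κ = 0.253.

In Tuesday's closed flask the curve starts with slope 0.208 d⁻¹, and that line reaches 52.0% at 2.5 d. The law integrates to t = T(p − κ ln s), so by the law that level takes 2.71 d. Taking back the excess at the slope there, 0.171 d⁻¹, leaves 48.4%. The knee, where s reaches κ, comes at 4.20 d, later than the end of Tuesday's run. Well past it, with s far below κ, Tuesday's curve turns pseudo-first-order, with time constant κT = 0.971 d, and runs towards the whole charge.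

Wednesday's tank balance is p = (τ/T)s/(κ + s), with τ/T = 6.51. With p near the whole charge, s comes to 4.59%, so p is 95.4%. By the law, that is more than the ceiling of 65.1% that full speed over 2.5 d gives the other set-ups, so this reckoning names Wednesday's. It stops short of Saturday's and Thursday's figures.

The forecast names Wednesday's, with 95.5%, 44.6%, 37.9% and 48.3% in the order asked, holding that “The 25 d tank wins simply through its ten-fold longer time”.

The simulation gives Wednesday's as best, with 95.6%, 44.6%, 37.9% and 48.3%, and Tuesday's flask ends with 51.5% of its starting material unreacted. With the starting material held, T varies inversely with the catalyst charge, so in Tuesday's flask at 0.558 mM of free catalyst it shortens to 3.44 d, and 2.5 d becomes 0.727 of T. The same share arises at 2.79 d with the present catalyst, and at each of these two settings Tuesday's answer has moved by 5 points.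

The constants used here were drawn at random within sensible limits; the run is a simulation.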